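**Plan**

1. The oxolane of the target (O1, C2 aryl, C3 CH2OH, C4 OH, C5 guaiacylmethyl; 2,3-trans, 3,4-trans, 4,5-cis, 2,5-cis) is the all-equatorial product of a Prins–pinacol annulation once the C4 hydroxyl is read as an acetyl group. Primed locants refer to the cis-dihydrobenzofuran.
2. Retrosynthesis: C4–O is cut first (Baeyer–Villiger), then O1–C2, C2–C3 and C4–C5 together, giving a cis-dihydrobenzofuran-5-carbaldehyde and an (E)-allylic 1,2-diol. The aldehyde is cut at C2'–C3' (rhodium carbenoid C–H insertion) and at the benzylic ether O–CH2 (Mitsunobu); the diol at aryl–CH2 (cuprate opening of methyl (S)-glycidate), C–CH3 and C–alkenyl.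
3. Forward: the dihydrobenzofuran ring closes first on the aldehyde fragment, the acyclic diol is built separately, the two are joined, and the oxolane closes in the key step; oxidation and deprotection finish the synthesis.
4. Stereochemistry: C5 is bought with the glycidate and relays C2, C3 and C4 through a chair transition state and the (E)-alkene; C2' and C3' (cis) come from the chiral dirhodium catalyst.
5. Both phenols are carried as acetates through the Lewis acid step, so that neither aryl ring can intercept or stabilise a cation; all acetates are removed in the last step.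

Key step: step 18

Assumption: Rh2(S-PTTL)4 is taken to give the (2R,3S)-cis ester in step 7; if the sense of induction proves opposite, its enantiomer Rh2(R-PTTL)4 replaces it and nothing else changes.

**Aldehyde fragment**

Step 1
Reactants: 1 (2-hydroxy-3-methoxyphenyl)acetic acid
Product: 2 methyl (2-hydroxy-3-methoxyphenyl)acetate
Conditions: MeOH, H2SO4 (cat.), reflux
Reagents that add atoms: methanol, SMILES: CO
Why: Fischer esterification in excess methanol should give the methyl ester and keep the ortho-hydroxy acid from lactonising.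

Step 2
Reactants: 2 methyl (2-hydroxy-3-methoxyphenyl)acetate
Product: 3 methyl (5-bromo-2-hydroxy-3-methoxyphenyl)acetate
Conditions: NBS, MeCN, 0 °C
Reagents that add atoms: N-bromosuccinimide, SMILES: O=C1CCC(=O)N1Br
Why: Electrophilic aromatic bromination should go para to the free phenol (C5), both ortho positions being occupied, as in the bromination of guaiacol.

Step 3
Reactants: 4 vanillin
Product: 5 4-formyl-2-methoxyphenyl pivalate
Conditions: PivCl, Et3N, DMAP (cat.), CH2Cl2, 0 °C → rt
Reagents that add atoms: pivaloyl chloride, SMILES: CC(C)(C)C(Cl)=O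
Why: O-Acylation of the phenol installs a hindered ester that should survive borohydride, Mitsunobu and DBU conditions.

Step 4
Reactants: 5 4-formyl-2-methoxyphenyl pivalate
Product: 6 4-(hydroxymethyl)-2-methoxyphenyl pivalate
Conditions: NaBH4, THF/MeOH, 0 °C
Reagents that add atoms: none
Why: Chemoselective borohydride reduction of the aryl aldehyde should leave the hindered aryl pivalate intact at 0 °C.

Step 5
Reactants: 3 methyl (5-bromo-2-hydroxy-3-methoxyphenyl)acetate; 6 4-(hydroxymethyl)-2-methoxyphenyl pivalate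
Product: 7 methyl {5-bromo-3-methoxy-2-[(3-methoxy-4-pivaloyloxybenzyl)oxy]phenyl}acetate
Conditions: PPh3, DIAD, THF, 0 °C → rt
Reagents that add atoms: none
Why: Mitsunobu etherification of a phenol with a primary benzylic alcohol should form the aryl benzyl ether under neutral conditions that spare both esters.

Step 6
Reactants: 7 methyl {5-bromo-3-methoxy-2-[(3-methoxy-4-pivaloyloxybenzyl)oxy]phenyl}acetate
Product: 8 methyl diazo{5-bromo-3-methoxy-2-[(3-methoxy-4-pivaloyloxybenzyl)oxy]phenyl}acetate
Conditions: p-ABSA, DBU, MeCN, 0 °C → rt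
Reagents that add atoms: 4-acetamidobenzenesulfonyl azide, SMILES: CC(=O)Nc1ccc(cc1)S(=O)(=O)N=[N+]=[N-]
Why: Regitz diazo transfer to the acidic arylacetate position should give the aryldiazoacetate directly.

Step 7
Reactants: 8 methyl diazo{5-bromo-3-methoxy-2-[(3-methoxy-4-pivaloyloxybenzyl)oxy]phenyl}acetate
Product: 9 methyl (2R,3S)-5-bromo-7-methoxy-2-(3-methoxy-4-pivaloyloxyphenyl)-2,3-dihydrobenzofuran-3-carboxylate (cis)
Conditions: Rh2(S-PTTL)4 (1 mol %; PTTL = N-phthaloyl-(S)-tert-leucinate), toluene, −60 °C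
Reagents that add atoms: none
Why: Intramolecular 1,5 C–H insertion of the donor/acceptor rhodium carbenoid into the benzylic ether C–H bond should close the dihydrobenzofuran, the chiral dirhodium tetracarboxylate setting C2' and C3' together with the cis relationship typical of this catalyst class.

Step 8
Reactants: 9 methyl (2R,3S)-5-bromo-7-methoxy-2-(3-methoxy-4-pivaloyloxyphenyl)-2,3-dihydrobenzofuran-3-carboxylate
Product: 10 4-[(2R,3R)-5-bromo-3-(hydroxymethyl)-7-methoxy-2,3-dihydrobenzofuran-2-yl]-2-methoxyphenol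
Conditions: iBu2AlH (6 equiv), CH2Cl2, −78 → 0 °C; aq. potassium sodium tartrate
Reagents that add atoms: none
Why: Hydride reduction with a non-basic aluminium hydride should take the ester to the primary alcohol without epimerising the acidic C3' position and cleave the pivalate in the same operation.

Step 9
Reactants: 10 4-[(2R,3R)-5-bromo-3-(hydroxymethyl)-7-methoxy-2,3-dihydrobenzofuran-2-yl]-2-methoxyphenol
Product: 11 [(2R,3R)-2-(4-acetoxy-3-methoxyphenyl)-5-bromo-7-methoxy-2,3-dihydrobenzofuran-3-yl]methyl acetate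
Conditions: Ac2O, pyridine, DMAP (cat.), CH2Cl2, 0 °C → rt
Reagents that add atoms: acetic anhydride, SMILES: CC(=O)OC(C)=O
Why: Acetylation of both hydroxyls protects them and turns the 2'-aryl group into a poor cation stabiliser, which guards the cis benzylic ether against ionisation in step 18.

Step 10
Reactants: 11 [(2R,3R)-2-(4-acetoxy-3-methoxyphenyl)-5-bromo-7-methoxy-2,3-dihydrobenzofuran-3-yl]methyl acetate
Product: 12 [(2R,3R)-2-(4-acetoxy-3-methoxyphenyl)-5-formyl-7-methoxy-2,3-dihydrobenzofuran-3-yl]methyl acetate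
Conditions: CO/H2 (1:1, 5 bar), Pd(OAc)2 (1 mol %), nBuP(1-adamantyl)2 (3 mol %), TMEDA, toluene, 100 °C
Reagents that add atoms: carbon monoxide, SMILES: [C-]#[O+]
Why: Palladium-catalysed reductive carbonylation (formylation) of the aryl bromide, through oxidative addition to zerovalent palladium, CO insertion and hydrogenolysis of the acyl complex, should give the aldehyde under non-nucleophilic conditions that the acetates tolerate.

**Diol fragment**

Step 11
Reactants: 13 tert-butyl(diphenyl)(prop-2-yn-1-yloxy)silane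
Product: 15 (E)-tert-butyl[(3-iodoprop-2-en-1-yl)oxy]diphenylsilane, via alkenylzirconocene chloride 14 (not isolated)
Conditions: Cp2Zr(H)Cl, THF, rt; then I2, 0 °C
Reagents that add atoms: iodine, SMILES: II
Why: Hydrozirconation of the terminal alkyne is a syn addition with zirconium at the terminus, and iodinolysis with retention should give the (E)-iodoalkene only.

Step 12
Reactants: 16 4-bromo-2-methoxyphenol
Product: 17 (4-bromo-2-methoxyphenoxy)(tert-butyl)dimethylsilane
Conditions: TBSCl, imidazole, DMF, rt
Reagents that add atoms: tert-butyldimethylsilyl chloride, SMILES: CC(C)(C)[Si](C)(C)Cl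
Why: Silylation of the phenol gives an ether that tolerates the Grignard, amide and organolithium steps and is later cleaved selectively by fluoride.

Step 13
Reactants: 17 (4-bromo-2-methoxyphenoxy)(tert-butyl)dimethylsilane; 18 methyl (S)-glycidate
Product: 20 methyl (2S)-3-[4-(tert-butyldimethylsilyloxy)-3-methoxyphenyl]-2-hydroxypropanoate, via arylmagnesium bromide 19 (not isolated)
Conditions: Mg, THF, 40 °C; then CuI (10 mol %), 18, THF, −40 → −20 °C; aq. NH4Cl
Reagents that add atoms: none
Why: Copper-catalysed epoxide opening by the aryl Grignard reagent should occur at the unsubstituted carbon faster than ester addition at low temperature, so the purchased stereocentre is not touched.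

Step 14
Reactants: 20 methyl (2S)-3-[4-(tert-butyldimethylsilyloxy)-3-methoxyphenyl]-2-hydroxypropanoate
Product: 21 (2S)-3-[4-(tert-butyldimethylsilyloxy)-3-methoxyphenyl]-2-hydroxy-N-methoxy-N-methylpropanamide
Conditions: MeNHOMe·HCl, iPrMgCl, THF, −20 → 0 °C
Reagents that add atoms: N,O-dimethylhydroxylamine hydrochloride, SMILES: CNOC.Cl
Why: Aminolysis of the ester by the chloromagnesium amide (Weinreb amide formation) is well known for unprotected α-hydroxy esters such as lactates and should not disturb the carbinol centre.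

Step 15
Reactants: 21 (2S)-3-[4-(tert-butyldimethylsilyloxy)-3-methoxyphenyl]-2-hydroxy-N-methoxy-N-methylpropanamide
Product: 22 (3S)-4-[4-(tert-butyldimethylsilyloxy)-3-methoxyphenyl]-3-hydroxybutan-2-one
Conditions: MeMgBr (3.5 equiv), THF, 0 °C; aq. NH4Cl
Reagents that add atoms: methylmagnesium bromide, SMILES: C[Mg]Br
Why: Grignard addition to the Weinreb amide should stop at the chelated tetrahedral intermediate and release the methyl ketone only on work-up.

Step 16
Reactants: 22 (3S)-4-[4-(tert-butyldimethylsilyloxy)-3-methoxyphenyl]-3-hydroxybutan-2-one; 15 (E)-tert-butyl[(3-iodoprop-2-en-1-yl)oxy]diphenylsilane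
Product: 24 (2S,3S,4E)-1-[4-(tert-butyldimethylsilyloxy)-3-methoxyphenyl]-6-(tert-butyldiphenylsilyloxy)-3-methylhex-4-ene-2,3-diol, via alkenyllithium 23 (not isolated)
Conditions: 15 (2.6 equiv), t-BuLi (5.2 equiv), Et2O, −78 °C; then 22, THF, −78 → −40 °C
Reagents that add atoms: none
Why: Iodine–lithium exchange with retention of the (E)-geometry and 1,2-addition to the ketone should give the diol; the first equivalent forms the lithium alkoxide, whose chelate is expected to favour the (3S)-carbinol drawn, although that centre is lost again in step 18.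

Step 17
Reactants: 24 (2S,3S,4E)-1-[4-(tert-butyldimethylsilyloxy)-3-methoxyphenyl]-6-(tert-butyldiphenylsilyloxy)-3-methylhex-4-ene-2,3-diol
Product: 26 4-[(2S,3S,4E)-6-(tert-butyldiphenylsilyloxy)-2,3-dihydroxy-3-methylhex-4-en-1-yl]-2-methoxyphenyl acetate, via tetrabutylammonium phenoxide 25 (not isolated)
Conditions: Bu4NF (1.05 equiv), THF, −20 → 0 °C; then Ac2O (1.5 equiv), 0 °C
Reagents that add atoms: acetic anhydride, SMILES: CC(=O)OC(C)=O
Why: Fluoride cleaves the aryl silyl ether far faster than the primary tert-butyldiphenylsilyl ether, and the phenoxide is acetylated in preference to the neutral hydroxyls, which lowers the nucleophilicity of the guaiacyl ring before the Lewis acid step.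

**Coupling and end game**

Step 18
Reactants: 26 4-[(2S,3S,4E)-6-(tert-butyldiphenylsilyloxy)-2,3-dihydroxy-3-methylhex-4-en-1-yl]-2-methoxyphenyl acetate; 12 [(2R,3R)-2-(4-acetoxy-3-methoxyphenyl)-5-formyl-7-methoxy-2,3-dihydrobenzofuran-3-yl]methyl acetate
Product: 28 {(2R,3R)-2-(4-acetoxy-3-methoxyphenyl)-5-[(2S,3R,4S,5S)-5-(4-acetoxy-3-methoxybenzyl)-4-acetyl-3-(tert-butyldiphenylsilyloxymethyl)oxolan-2-yl]-7-methoxy-2,3-dihydrobenzofuran-3-yl}methyl acetate, via dioxolane acetal 27 (not isolated)
Conditions: MgSO4, SnCl4 (3 equiv), CH2Cl2, −78 → −20 °C; Et3N, aq. NaHCO3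
Reagents that add atoms: none
Why: SnCl4 condenses the secondary hydroxyl of 26 with 12 (through dioxolane 27), opens the acetal at the tertiary allylic oxygen to the aryl-stabilised (E)-oxocarbenium ion on the C5 oxygen, lets the distal alkene carbon attack it (C2–C3) and quenches the developing C4 cation by a pinacol 1,2-shift of C5 away from the stannylated carbinol carbon (C4–C5), which thereby becomes the acetyl carbonyl. The closest known reaction type is the Lewis acid-promoted Prins–pinacol synthesis of 3-acyltetrahydrofurans from allylic 1,2-diols and aldehydes. The only ring formed, the oxolane, arises from a 6-endo-trig Prins closure to an oxanyl cation in a chair, followed by ring contraction through the suprafacial shift. C2 is set by the equatorial aryl group of the (E)-oxocarbenium ion relative to the equatorial guaiacylmethyl group at the purchased C5 centre (2,5-cis), C3 by the (E)-alkene, which places the CH2OSi arm equatorial (2,3-trans), and C4 by the suprafacial migration, which leaves the acetyl group cis to the C5 substituent and trans to C3. The step needs the alkene, and not an aryl ring or a benzylic ether, to answer the cation: the acetates make the guaiacyl ring a poor partner for an oxa-Pictet–Spengler closure and leave the C2' benzylic ether without a strong para donor, the tert-butyldiphenylsilyl ether tolerates SnCl4 at low temperature, and any epimerisation at the ionisable C2 would drain to the same all-equatorial isomer. Either epimer of the tertiary carbinol converges because that carbon ends as the carbonyl group.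

Step 19
Reactants: 28 the 4-acetyloxolane of step 18
Product: 29 {(2R,3R)-2-(4-acetoxy-3-methoxyphenyl)-5-[(2S,3R,4S,5S)-4-acetoxy-5-(4-acetoxy-3-methoxybenzyl)-3-(tert-butyldiphenylsilyloxymethyl)oxolan-2-yl]-7-methoxy-2,3-dihydrobenzofuran-3-yl}methyl acetate
Conditions: mCPBA, NaHCO3, CH2Cl2, 0 °C → rt
Reagents that add atoms: 3-chloroperoxybenzoic acid, SMILES: OOC(=O)c1cccc(Cl)c1
Why: In the Baeyer–Villiger oxidation the secondary C4 migrates in preference to methyl and with retention, so the acetyl group should become the C4 acetate of unchanged configuration, the bicarbonate buffer protecting the benzylic ethers.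

Step 20
Reactants: 29 the C4 acetate silyl ether of step 19
Product: 30 {(2R,3R)-2-(4-acetoxy-3-methoxyphenyl)-5-[(2S,3R,4S,5S)-4-acetoxy-5-(4-acetoxy-3-methoxybenzyl)-3-(hydroxymethyl)oxolan-2-yl]-7-methoxy-2,3-dihydrobenzofuran-3-yl}methyl acetate
Conditions: Bu4NF, AcOH (1:1), THF, 0 °C → rt
Reagents that add atoms: none
Why: Fluoride-mediated desilylation, buffered with acetic acid, should free the primary alcohol while the product is still lipophilic enough for easy purification.

Step 21
Reactants: 30 the tetraacetate of step 20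
Product: 31 the target, (2S,3S,4S,5S)-oxolane carrying the (2R,3R)-cis-2-(4-hydroxy-3-methoxyphenyl)-3-(hydroxymethyl)-7-methoxy-2,3-dihydrobenzofuran-5-yl group at C2, CH2OH at C3, OH at C4 and the 4-hydroxy-3-methoxybenzyl group at C5
Conditions: K2CO3, MeOH, 0 °C → rt; then AcOH to neutral
Reagents that add atoms: none
Why: Base-catalysed transesterification with methanol should remove the two aryl and two alkyl acetates under conditions mild enough to leave the cis-dihydrobenzofuran and the oxolane stereocentres untouched.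

**Compound list**

1 | (2-hydroxy-3-methoxyphenyl)acetic acid | COc1cccc(CC(=O)O)c1O | starting material
2 | methyl (2-hydroxy-3-methoxyphenyl)acetate | COC(=O)Cc1cccc(OC)c1O | intermediate
3 | methyl (5-bromo-2-hydroxy-3-methoxyphenyl)acetate | COC(=O)Cc1cc(Br)cc(OC)c1O | intermediate
4 | vanillin | COc1cc(C=O)ccc1O | starting material
5 | 4-formyl-2-methoxyphenyl pivalate | COc1cc(C=O)ccc1OC(=O)C(C)(C)C | intermediate
6 | 4-(hydroxymethyl)-2-methoxyphenyl pivalate | COc1cc(CO)ccc1OC(=O)C(C)(C)C | intermediate
7 | methyl {5-bromo-3-methoxy-2-[(3-methoxy-4-pivaloyloxybenzyl)oxy]phenyl}acetate | COC(=O)Cc1cc(Br)cc(OC)c1OCc1ccc(OC(=O)C(C)(C)C)c(OC)c1 | intermediate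
8 | methyl diazo{5-bromo-3-methoxy-2-[(3-methoxy-4-pivaloyloxybenzyl)oxy]phenyl}acetate | COC(=O)C(=[N+]=[N-])c1cc(Br)cc(OC)c1OCc1ccc(OC(=O)C(C)(C)C)c(OC)c1 | intermediate
9 | methyl (2R,3S)-5-bromo-7-methoxy-2-(3-methoxy-4-pivaloyloxyphenyl)-2,3-dihydrobenzofuran-3-carboxylate (cis) | Brc1cc(OC)c2c(c1)[C@H](C(=O)OC)[C@H](c1ccc(OC(=O)C(C)(C)C)c(OC)c1)O2 | intermediate
10 | 4-[(2R,3R)-5-bromo-3-(hydroxymethyl)-7-methoxy-2,3-dihydrobenzofuran-2-yl]-2-methoxyphenol (cis) | Brc1cc(OC)c2c(c1)[C@H](CO)[C@H](c1ccc(O)c(OC)c1)O2 | intermediate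
11 | [(2R,3R)-2-(4-acetoxy-3-methoxyphenyl)-5-bromo-7-methoxy-2,3-dihydrobenzofuran-3-yl]methyl acetate | Brc1cc(OC)c2c(c1)[C@H](COC(C)=O)[C@H](c1ccc(OC(C)=O)c(OC)c1)O2 | intermediate
12 | [(2R,3R)-2-(4-acetoxy-3-methoxyphenyl)-5-formyl-7-methoxy-2,3-dihydrobenzofuran-3-yl]methyl acetate | O=Cc1cc(OC)c2c(c1)[C@H](COC(C)=O)[C@H](c1ccc(OC(C)=O)c(OC)c1)O2 | intermediate
13 | tert-butyl(diphenyl)(prop-2-yn-1-yloxy)silane | C#CCO[Si](c1ccccc1)(c1ccccc1)C(C)(C)C | starting material
14 | (E)-[3-(tert-butyldiphenylsilyloxy)prop-1-en-1-yl]zirconocene chloride, cyclopentadienyl ligands drawn σ-bonded (not isolated) | CC(C)(C)[Si](c1ccccc1)(c1ccccc1)OC/C=C/[Zr](Cl)(C1C=CC=C1)C1C=CC=C1 | intermediate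
15 | (E)-tert-butyl[(3-iodoprop-2-en-1-yl)oxy]diphenylsilane | CC(C)(C)[Si](c1ccccc1)(c1ccccc1)OC/C=C/I | intermediate
16 | 4-bromo-2-methoxyphenol | COc1cc(Br)ccc1O | starting material
17 | (4-bromo-2-methoxyphenoxy)(tert-butyl)dimethylsilane | COc1cc(Br)ccc1O[Si](C)(C)C(C)(C)C | intermediate
18 | methyl (S)-glycidate | COC(=O)[C@@H]1CO1 | starting material
19 | [4-(tert-butyldimethylsilyloxy)-3-methoxyphenyl]magnesium bromide (not isolated) | COc1cc([Mg]Br)ccc1O[Si](C)(C)C(C)(C)C | intermediate
20 | methyl (2S)-3-[4-(tert-butyldimethylsilyloxy)-3-methoxyphenyl]-2-hydroxypropanoate | COC(=O)[C@@H](O)Cc1ccc(O[Si](C)(C)C(C)(C)C)c(OC)c1 | intermediate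
21 | (2S)-3-[4-(tert-butyldimethylsilyloxy)-3-methoxyphenyl]-2-hydroxy-N-methoxy-N-methylpropanamide | CON(C)C(=O)[C@@H](O)Cc1ccc(O[Si](C)(C)C(C)(C)C)c(OC)c1 | intermediate
22 | (3S)-4-[4-(tert-butyldimethylsilyloxy)-3-methoxyphenyl]-3-hydroxybutan-2-one | CC(=O)[C@@H](O)Cc1ccc(O[Si](C)(C)C(C)(C)C)c(OC)c1 | intermediate
23 | (E)-[3-(tert-butyldiphenylsilyloxy)prop-1-en-1-yl]lithium (not isolated) | [Li]/C=C/CO[Si](c1ccccc1)(c1ccccc1)C(C)(C)C | intermediate
24 | (2S,3S,4E)-1-[4-(tert-butyldimethylsilyloxy)-3-methoxyphenyl]-6-(tert-butyldiphenylsilyloxy)-3-methylhex-4-ene-2,3-diol (expected major C3 epimer drawn) | COc1cc(C[C@H](O)[C@@](C)(O)/C=C/CO[Si](c2ccccc2)(c2ccccc2)C(C)(C)C)ccc1O[Si](C)(C)C(C)(C)C | intermediate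
25 | tetrabutylammonium phenoxide of diol 24 after loss of the aryl silyl group (not isolated) | COc1cc(C[C@H](O)[C@@](C)(O)/C=C/CO[Si](c2ccccc2)(c2ccccc2)C(C)(C)C)ccc1[O-].CCCC[N+](CCCC)(CCCC)CCCC | intermediate
26 | 4-[(2S,3S,4E)-6-(tert-butyldiphenylsilyloxy)-2,3-dihydroxy-3-methylhex-4-en-1-yl]-2-methoxyphenyl acetate | COc1cc(C[C@H](O)[C@@](C)(O)/C=C/CO[Si](c2ccccc2)(c2ccccc2)C(C)(C)C)ccc1OC(C)=O | intermediate
27 | 2-aryl-1,3-dioxolane from the two hydroxyls of 26 and the formyl carbon of 12, diol centres unchanged, acetal carbon unassigned (not isolated) | COc1cc(C[C@@H]2OC(c3cc(OC)c4c(c3)[C@H](COC(C)=O)[C@H](c3ccc(OC(C)=O)c(OC)c3)O4)O[C@@]2(C)/C=C/CO[Si](c3ccccc3)(c3ccccc3)C(C)(C)C)ccc1OC(C)=O | intermediate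
28 | (2S,3R,4S,5S)-oxolane: C2 the (2R,3R)-2-(4-acetoxy-3-methoxyphenyl)-3-(acetoxymethyl)-7-methoxy-2,3-dihydrobenzofuran-5-yl group, C3 CH2OSi(tBu)Ph2, C4 acetyl, C5 4-acetoxy-3-methoxybenzyl | COc1cc(C[C@@H]2O[C@H](c3cc(OC)c4c(c3)[C@H](COC(C)=O)[C@H](c3ccc(OC(C)=O)c(OC)c3)O4)[C@@H](CO[Si](c3ccccc3)(c3ccccc3)C(C)(C)C)[C@@H]2C(C)=O)ccc1OC(C)=O | intermediate
29 | as 28 with acetoxy in place of acetyl at C4, (2S,3R,4S,5S)-oxolane | COc1cc(C[C@@H]2O[C@H](c3cc(OC)c4c(c3)[C@H](COC(C)=O)[C@H](c3ccc(OC(C)=O)c(OC)c3)O4)[C@@H](CO[Si](c3ccccc3)(c3ccccc3)C(C)(C)C)[C@@H]2OC(C)=O)ccc1OC(C)=O | intermediate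
30 | as 29 with free CH2OH at C3, (2S,3R,4S,5S)-oxolane | COc1cc(C[C@@H]2O[C@H](c3cc(OC)c4c(c3)[C@H](COC(C)=O)[C@H](c3ccc(OC(C)=O)c(OC)c3)O4)[C@@H](CO)[C@@H]2OC(C)=O)ccc1OC(C)=O | intermediate
31 | CNP0179668.1, (2S,3S,4S,5S)-oxolane with (2R,3R)-cis-dihydrobenzofuran | COc1cc(C[C@@H]2O[C@H](c3cc(OC)c4c(c3)[C@H](CO)[C@H](c3ccc(O)c(OC)c3)O4)[C@@H](CO)[C@@H]2O)ccc1O | target

**Count**

Total steps: 21. Longest linear sequence: 12 steps (steps 1, 2, 5–10, 18–21).

**Steps most likely to fail**

Step 18. The cation may be lost before the alkene engages. Water released by the condensation turns SnCl4 into a protic acid, which can ionise the tertiary allylic C–O bond or strip the silyl ether. The allylic silyloxy group also slows the Prins closure, which gives time for capture by the guaiacyl ring or for an oxonia-Cope/aldol detour that would loosen the C5 configuration. The fallback separates acetal formation from rearrangement under strictly anhydrous conditions. It sets out from 26: treatment with Me3SiOTf and 2,6-lutidine (CH2Cl2, −78 °C) should give the bis(trimethylsilyl) ether F1. F1 and aldehyde 12 are then joined by silyl triflate-catalysed acetalisation (Me3SiOTf cat., CH2Cl2, −78 °C), which produces no water, and dioxolane 27 is isolated. Rearrangement of pure 27 with SnCl4 (CH2Cl2 or MeNO2, −78 → −20 °C) rejoins the route at 28.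

Step 7. Facial discrimination at the rhodium carbenoid may be insufficient, or the cis preference may erode, because the methoxy group flanking the benzyloxy arm changes its preferred conformation relative to simpler substrates. The fallback replaces catalyst control of absolute configuration by separation of covalent diastereomers. It sets out from 10 of whatever enantiomeric purity the insertion delivers (trans material having been removed by chromatography at the ester stage). Acylation of both hydroxyls with (1S)-camphanoyl chloride (pyridine, DMAP, CH2Cl2) should give the bis-camphanate F2. The diastereomer derived from (2R,3R)-10 is purified by crystallisation or chromatography and methanolysed (K2CO3, MeOH, 0 °C), which returns enantiopure 10 to the route.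

Step 10. Carbonylation of the electron-rich aryl bromide may stall, with hydrodebromination competing and prolonged heating at 100 °C threatening the acetates. The fallback installs the formyl group by halogen–lithium exchange before the acetates are in place. It sets out from 10: silylation of both hydroxyls (TBSCl, imidazole, DMF) should give the bis(silyl) ether F3. Bromine–lithium exchange (t-BuLi, THF, −78 °C) and quenching with DMF should give the aldehyde F4. Buffered desilylation (Bu4NF, AcOH, THF) should give the hydroxy phenol aldehyde F5, and acetylation (Ac2O, pyridine) rejoins the route at 12.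

Further compounds
F1 | step 18 | bis(trimethylsilyl) ether of diol 26 | COc1cc(C[C@H](O[Si](C)(C)C)[C@@](C)(O[Si](C)(C)C)/C=C/CO[Si](c2ccccc2)(c2ccccc2)C(C)(C)C)ccc1OC(C)=O
F2 | step 7 | bis[(1S,4R)-camphanate] of 10 (phenol and primary alcohol both acylated) | Brc1cc(OC)c2c(c1)[C@H](COC(=O)[C@@]13CC[C@@](C)(C(=O)O1)C3(C)C)[C@H](c1ccc(OC(=O)[C@@]34CC[C@@](C)(C(=O)O3)C4(C)C)c(OC)c1)O2
F3 | step 10 | bis(tert-butyldimethylsilyl) ether of 10 | Brc1cc(OC)c2c(c1)[C@H](CO[Si](C)(C)C(C)(C)C)[C@H](c1ccc(O[Si](C)(C)C(C)(C)C)c(OC)c1)O2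
F4 | step 10 | (2R,3R)-2-[4-(tert-butyldimethylsilyloxy)-3-methoxyphenyl]-3-(tert-butyldimethylsilyloxymethyl)-7-methoxy-2,3-dihydrobenzofuran-5-carbaldehyde | O=Cc1cc(OC)c2c(c1)[C@H](CO[Si](C)(C)C(C)(C)C)[C@H](c1ccc(O[Si](C)(C)C(C)(C)C)c(OC)c1)O2
F5 | step 10 | (2R,3R)-2-(4-hydroxy-3-methoxyphenyl)-3-(hydroxymethyl)-7-methoxy-2,3-dihydrobenzofuran-5-carbaldehyde | O=Cc1cc(OC)c2c(c1)[C@H](CO)[C@H](c1ccc(O)c(OC)c1)O2
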